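**Retrosynthetic overview**
1. Target ⇐ trimethyl-protected 28 (one-pot S-dealkylation) ⇐ 2-decalone 22 (isopropylidene by β-lactone olefination).
2. 22 ⇐ tricyclic 2-pyranone 20 (hydrogenation, then enol-lactone methanolysis, which sets C1 by protonation); the arylmethyl group comes from aldehyde 14 + aryl Grignard, then deoxygenation.
3. Key step: 14 ⇐ achiral pyranone triene-enal 13 by a catalytic enantioselective intramolecular Diels–Alder reaction that closes both carbocycles and sets C4a, C5, C6 and C8a at once.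
4. 13 ⇐ 5-iodo-2-pyranone 7 + dienyl metal (from enyne 10); 7 ⇐ (Z)-enynoate 6 (iodolactonisation) ⇐ alkynyl enal 4 + methyl (Z)-3-iodoacrylate.
5. Ring order: pyranone first (temporary; it carries C1, C2 and the acid chain), then both decalin rings together, then the pyranone is opened.

Assumption: (S)-configured Corey oxazaborolidinium catalysts are taken to send dienes to the Re face of C-α of 2-methyl enals; the key step needs Si-face attack, so the (R)-catalyst is written (if the sense is the reverse, the (S)-catalyst is used and nothing else changes).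
Locants C1, C2, C4a, C5, C6, C8a are those of the decalin in the target's IUPAC name; α/β are relative to the β angular methyl.

**Route**

Step 1
Reactants: 1 pent-4-yn-1-ol; 2 2-(triphenyl-λ5-phosphanylidene)propanal
Product: 4 (2E)-2-methylhept-2-en-6-ynal, via pent-4-ynal 3 (not isolated)
Conditions: Dess–Martin periodinane, CH2Cl2, 0 °C → rt; then 2, 40 °C
Reagents that add atoms: none
Why: Dess–Martin oxidation gives the volatile alkynal, which is trapped in the flask by a Wittig reaction with the stabilised formyl ylide, giving the (E)-enal (chain trans to CHO) whose geometry later fixes C5.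

Step 2
Reactants: 4 (2E)-2-methylhept-2-en-6-ynal; 5 methyl (2Z)-3-iodoprop-2-enoate
Product: 6 methyl (2Z,8E)-9-methyl-10-oxodeca-2,8-dien-4-ynoate
Conditions: Pd(PPh3)2Cl2 (2 mol%), CuI (4 mol%), Et3N, THF, rt
Reagents that add atoms: none
Why: Sonogashira coupling of the terminal alkyne with the vinyl iodide retains the Z geometry needed for lactonisation and tolerates the enal.

Step 3
Reactants: 6 methyl (2Z,8E)-9-methyl-10-oxodeca-2,8-dien-4-ynoate
Product: 7 5-iodo-6-[(3E)-4-methyl-5-oxopent-3-en-1-yl]-2H-pyran-2-one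
Conditions: ICl (1.2 equiv), CH2Cl2, −78 °C → rt
Reagents that add atoms: iodine monochloride (ICl)
Why: Electrophilic iodocyclisation (6-endo-dig iodolactonisation of a (Z)-2-en-4-ynoate): the ester carbonyl oxygen attacks the iodonium-activated alkyne at the alkyl-bearing carbon and chloride removes the O-methyl group, while the electron-poor enal C=C is left alone.

Step 4
Reactants: 8 prop-1-yn-1-ylmagnesium bromide; 9 (1E)-1-bromoprop-1-ene
Product: 10 (4E)-hex-4-en-2-yne
Conditions: Pd(PPh3)4 (3 mol%), THF, 0 °C → rt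
Reagents that add atoms: none
Why: Palladium-catalysed Kumada-type coupling of an alkynyl Grignard reagent with an alkenyl bromide retains the E geometry.

Step 5
Reactants: 10 (4E)-hex-4-en-2-yne; 7 5-iodo-6-[(3E)-4-methyl-5-oxopent-3-en-1-yl]-2H-pyran-2-one
Product: 13 5-[(2E,4E)-hexa-2,4-dien-2-yl]-6-[(3E)-4-methyl-5-oxopent-3-en-1-yl]-2H-pyran-2-one, via alkenylzirconocene chloride 11 (not isolated), via alkenylzinc chloride 12 (not isolated)
Conditions: Cp2Zr(H)Cl (0.95 equiv per 10), THF, rt; ZnCl2; then 7, Pd(PPh3)4 (5 mol%), THF, rt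
Reagents that add atoms: none
Why: syn-Hydrozirconation (Schwartz reagent) puts zirconium on the less hindered methyl-bearing alkyne carbon, and Negishi coupling after Zr-to-Zn transmetalation proceeds with retention, so the pyranone ends up trans to the propenyl group ((2E,4E)-diene, methyl inside).

Step 6
Reactants: 13 5-[(2E,4E)-hexa-2,4-dien-2-yl]-6-[(3E)-4-methyl-5-oxopent-3-en-1-yl]-2H-pyran-2-one
Product: 14 (6aS,7S,8S,10aR)-7,8,10a-trimethyl-3-oxo-5,6,6a,7,8,10a-hexahydro-3H-benzo[f]chromene-7-carbaldehyde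
Conditions: (R)-B-o-tolyl oxazaborolidine from (R)-α,α-diphenylprolinol, activated 1:1 by Tf2NH (20 mol%), CH2Cl2, −78 → −20 °C
Reagents that add atoms: none
Why: Catalytic enantioselective intramolecular Diels–Alder reaction (Corey cationic oxazaborolidine activation of a 2-methyl enal): the diene adds to the Si face of C-α through the endo-CHO transition state with the tether anti, so suprafacial addition turns the E-enal into ring-fusion H cis to CHO (trans ring fusion), the E,E-diene into the secondary methyl cis to the bond toward the pyranone, and the endo rule puts CHO cis to that methyl, which sets the four centres that become C4a, C5, C6 and C8a while both carbocycles close.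

Step 7
Reactants: 15 4-methoxy-2-methylphenol
Product: 16 2-bromo-4-methoxy-6-methylphenol
Conditions: Br2 (1.0 equiv), CH2Cl2, 0 °C
Reagents that add atoms: bromine (BrBr)
Why: Electrophilic aromatic bromination is directed ortho to the free OH (para is blocked by OMe), so only one regioisomer forms.

Step 8
Reactants: 16 2-bromo-4-methoxy-6-methylphenol
Product: 17 1-bromo-2,5-dimethoxy-3-methylbenzene
Conditions: MeI, K2CO3, acetone, reflux
Reagents that add atoms: iodomethane (CI)
Why: Williamson ether synthesis (O-methylation of the phenol).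

Step 9
Reactants: 17 1-bromo-2,5-dimethoxy-3-methylbenzene; 14 (6aS,7S,8S,10aR)-7,8,10a-trimethyl-3-oxo-5,6,6a,7,8,10a-hexahydro-3H-benzo[f]chromene-7-carbaldehyde
Product: 19 (6aS,7S,8S,10aR)-7-[(2,5-dimethoxy-3-methylphenyl)(hydroxy)methyl]-7,8,10a-trimethyl-5,6,6a,7,8,10a-hexahydro-3H-benzo[f]chromen-3-one (carbinol epimers), via arylmagnesium bromide 18 (not isolated)
Conditions: Mg, THF, 50 °C; then 14, THF, −78 → −40 °C; aqueous work-up
Reagents that add atoms: none
Why: Grignard addition: at low temperature the aldehyde is far more electrophilic than the 2-pyranone, and the uncontrolled carbinol centre is removed in step 10.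

Step 10
Reactants: 19 (6aS,7S,8S,10aR)-7-[(2,5-dimethoxy-3-methylphenyl)(hydroxy)methyl]-7,8,10a-trimethyl-5,6,6a,7,8,10a-hexahydro-3H-benzo[f]chromen-3-one
Product: 20 (6aR,7S,8S,10aR)-7-[(2,5-dimethoxy-3-methylphenyl)methyl]-7,8,10a-trimethyl-5,6,6a,7,8,10a-hexahydro-3H-benzo[f]chromen-3-one
Conditions: Et3SiH (3 equiv), TFA (5 equiv), CH2Cl2, 0 °C
Reagents that add atoms: none
Why: Ionic hydrogenation (benzylic deoxygenation): TFA ionises the carbinol to an o-methoxy-stabilised benzylic cation that triethylsilane reduces, while the pyranone and the disubstituted alkene do not react and no stereocentre is touched.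

Step 11
Reactants: 20 (6aR,7S,8S,10aR)-7-[(2,5-dimethoxy-3-methylphenyl)methyl]-7,8,10a-trimethyl-5,6,6a,7,8,10a-hexahydro-3H-benzo[f]chromen-3-one
Product: 22 methyl 3-[(1S,4aR,5S,6S,8aR)-5-[(2,5-dimethoxy-3-methylphenyl)methyl]-5,6,8a-trimethyl-2-oxodecahydronaphthalen-1-yl]propanoate, via enol lactone 21 (not isolated)
Conditions: H2 (1 atm), 10% Pd/C, EtOAc, rt; filter, evaporate; TsOH·H2O (10 mol%), MeOH, 0 °C
Reagents that add atoms: methanol (CO)
Why: Heterogeneous hydrogenation saturates the two disubstituted C=C bonds but not the tetrasubstituted enol-lactone C=C, and acid-catalysed methanolysis of the enol lactone then releases the ketone by ketonisation with axial protonation of C1 from the α face (anti to the axial C8a methyl), which sets C1 with the side chain equatorial.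

Step 12
Reactants: 23 2-methylpropanoyl chloride; 24 benzenethiol
Product: 25 S-phenyl 2-methylpropanethioate
Conditions: pyridine, CH2Cl2, 0 °C → rt
Reagents that add atoms: none
Why: Acylation of the thiol by the acid chloride (thioesterification).

Step 13
Reactants: 22 methyl 3-[(1S,4aR,5S,6S,8aR)-5-[(2,5-dimethoxy-3-methylphenyl)methyl]-5,6,8a-trimethyl-2-oxodecahydronaphthalen-1-yl]propanoate; 25 S-phenyl 2-methylpropanethioate
Product: 27 methyl 3-[(1S,4aR,5S,6S,8aR)-5-[(2,5-dimethoxy-3-methylphenyl)methyl]-3',3',5,6,8a-pentamethyl-4'-oxooctahydro-1H-spiro[naphthalene-2,2'-oxetan]-1-yl]propanoate (spiro epimers), via lithium thioester enolate 26 (not isolated)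
Conditions: LDA, THF, −78 °C; then 22, −78 → 0 °C; aqueous work-up
Reagents that add atoms: none
Why: Danheiser β-lactone synthesis: aldol addition of the thioester lithium enolate to the ketone followed by lactonisation with loss of thiophenoxide; the spiro centre is a mixture that does not matter, and C1, if enolised, is re-protonated axially on work-up.

Step 14
Reactants: 27 methyl 3-[(1S,4aR,5S,6S,8aR)-5-[(2,5-dimethoxy-3-methylphenyl)methyl]-3',3',5,6,8a-pentamethyl-4'-oxooctahydro-1H-spiro[naphthalene-2,2'-oxetan]-1-yl]propanoate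
Product: 28 methyl 3-[(1S,4aR,5S,6S,8aR)-5-[(2,5-dimethoxy-3-methylphenyl)methyl]-5,6,8a-trimethyl-2-(propan-2-ylidene)decahydronaphthalen-1-yl]propanoate
Conditions: mesitylene, 160 °C
Reagents that add atoms: none
Why: Thermal decarboxylation of the β-lactone ([2+2] cycloreversion) gives the tetrasubstituted alkene regiospecifically at C2 without touching C1.

Step 15
Reactants: 28 methyl 3-[(1S,4aR,5S,6S,8aR)-5-[(2,5-dimethoxy-3-methylphenyl)methyl]-5,6,8a-trimethyl-2-(propan-2-ylidene)decahydronaphthalen-1-yl]propanoate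
Product: 29 3-[(1S,4aR,5S,6S,8aR)-5-[(2,5-dihydroxy-3-methylphenyl)methyl]-5,6,8a-trimethyl-2-(propan-2-ylidene)decahydronaphthalen-1-yl]propanoic acid
Conditions: NaSEt (10 equiv), DMF, 140 °C, Ar; then degassed 1 M HCl
Reagents that add atoms: none
Why: Nucleophilic (SN2) demethylation by thiolate cleaves both aryl methyl ethers and the methyl ester without acid, so the tetrasubstituted alkene and all stereocentres survive.

**Compound list**

1 | pent-4-yn-1-ol | C#CCCCO | starting material
2 | 2-(triphenyl-λ5-phosphanylidene)propanal | CC(C=O)=P(c1ccccc1)(c1ccccc1)c1ccccc1 | starting material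
3 | pent-4-ynal | C#CCCC=O | intermediate
4 | (2E)-2-methylhept-2-en-6-ynal | C#CCC/C=C(\C)C=O | intermediate
5 | methyl (2Z)-3-iodoprop-2-enoate | COC(=O)/C=C\I | starting material
6 | methyl (2Z,8E)-9-methyl-10-oxodeca-2,8-dien-4-ynoate | COC(=O)/C=C\C#CCC/C=C(\C)C=O | intermediate
7 | 5-iodo-6-[(3E)-4-methyl-5-oxopent-3-en-1-yl]-2H-pyran-2-one | O=C1C=CC(I)=C(CC/C=C(\C)C=O)O1 | intermediate
8 | prop-1-yn-1-ylmagnesium bromide | CC#C[Mg]Br | starting material
9 | (1E)-1-bromoprop-1-ene | C/C=C/Br | starting material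
10 | (4E)-hex-4-en-2-yne | CC#C/C=C/C | intermediate
11 | chlorobis(cyclopentadienyl)[(2E,4E)-hexa-2,4-dien-2-yl]zirconium | C/C=C/C=C(\C)[Zr](Cl)(C1C=CC=C1)C1C=CC=C1 | intermediate
12 | chloro[(2E,4E)-hexa-2,4-dien-2-yl]zinc | C/C=C/C=C(\C)[Zn]Cl | intermediate
13 | 5-[(2E,4E)-hexa-2,4-dien-2-yl]-6-[(3E)-4-methyl-5-oxopent-3-en-1-yl]-2H-pyran-2-one | O=C1C=CC(/C(C)=C/C=C/C)=C(CC/C=C(\C)C=O)O1 | intermediate
14 | (6aS,7S,8S,10aR)-7,8,10a-trimethyl-3-oxo-5,6,6a,7,8,10a-hexahydro-3H-benzo[f]chromene-7-carbaldehyde (6a-H α, 7-CHO α, 7-Me β, 8-Me α, 10a-Me β) | O=C1C=CC2=C(O1)CC[C@H]3[C@@]2(C)C=C[C@H](C)[C@]3(C)C=O | intermediate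
15 | 4-methoxy-2-methylphenol | COc1ccc(O)c(C)c1 | starting material
16 | 2-bromo-4-methoxy-6-methylphenol | COc1cc(C)c(O)c(Br)c1 | intermediate
17 | 1-bromo-2,5-dimethoxy-3-methylbenzene | COc1cc(C)c(OC)c(Br)c1 | intermediate
18 | (2,5-dimethoxy-3-methylphenyl)magnesium bromide | COc1cc(C)c(OC)c([Mg]Br)c1 | intermediate
19 | (6aS,7S,8S,10aR)-7-[(2,5-dimethoxy-3-methylphenyl)(hydroxy)methyl]-7,8,10a-trimethyl-5,6,6a,7,8,10a-hexahydro-3H-benzo[f]chromen-3-one (carbinol epimers) | O=C1C=CC2=C(O1)CC[C@H]3[C@@]2(C)C=C[C@H](C)[C@]3(C)C(O)c1cc(OC)cc(C)c1OC | intermediate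
20 | (6aR,7S,8S,10aR)-7-[(2,5-dimethoxy-3-methylphenyl)methyl]-7,8,10a-trimethyl-5,6,6a,7,8,10a-hexahydro-3H-benzo[f]chromen-3-one | O=C1C=CC2=C(O1)CC[C@H]3[C@@]2(C)C=C[C@H](C)[C@]3(C)Cc1cc(OC)cc(C)c1OC | intermediate
21 | (6aR,7S,8S,10aR)-7-[(2,5-dimethoxy-3-methylphenyl)methyl]-7,8,10a-trimethyl-1,2,5,6,6a,7,8,9,10,10a-decahydro-3H-benzo[f]chromen-3-one | O=C1CCC2=C(O1)CC[C@H]3[C@@]2(C)CC[C@H](C)[C@]3(C)Cc1cc(OC)cc(C)c1OC | intermediate
22 | methyl 3-[(1S,4aR,5S,6S,8aR)-5-[(2,5-dimethoxy-3-methylphenyl)methyl]-5,6,8a-trimethyl-2-oxodecahydronaphthalen-1-yl]propanoate | O=C1CC[C@H]2[C@@](C)(CC[C@H](C)[C@]2(C)Cc2cc(OC)cc(C)c2OC)[C@@H]1CCC(=O)OC | intermediate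
23 | 2-methylpropanoyl chloride | CC(C)C(=O)Cl | starting material
24 | benzenethiol | Sc1ccccc1 | starting material
25 | S-phenyl 2-methylpropanethioate | CC(C)C(=O)Sc1ccccc1 | intermediate
26 | lithium 2-methyl-1-(phenylsulfanyl)prop-1-en-1-olate | CC(C)=C([O-])Sc1ccccc1.[Li+] | intermediate
27 | methyl 3-[(1S,4aR,5S,6S,8aR)-5-[(2,5-dimethoxy-3-methylphenyl)methyl]-3',3',5,6,8a-pentamethyl-4'-oxooctahydro-1H-spiro[naphthalene-2,2'-oxetan]-1-yl]propanoate (spiro epimers) | CC1(C)C(=O)OC12CC[C@H]3[C@@](C)(CC[C@H](C)[C@]3(C)Cc3cc(OC)cc(C)c3OC)[C@@H]2CCC(=O)OC | intermediate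
28 | methyl 3-[(1S,4aR,5S,6S,8aR)-5-[(2,5-dimethoxy-3-methylphenyl)methyl]-5,6,8a-trimethyl-2-(propan-2-ylidene)decahydronaphthalen-1-yl]propanoate | CC(C)=C1CC[C@H]2[C@@](C)(CC[C@H](C)[C@]2(C)Cc2cc(OC)cc(C)c2OC)[C@@H]1CCC(=O)OC | intermediate
29 | 3-[(1S,4aR,5S,6S,8aR)-5-[(2,5-dihydroxy-3-methylphenyl)methyl]-5,6,8a-trimethyl-2-(propan-2-ylidene)decahydronaphthalen-1-yl]propanoic acid | CC(C)=C1CC[C@H]2[C@@](C)(CC[C@H](C)[C@]2(C)Cc2cc(O)cc(C)c2O)[C@@H]1CCC(=O)O | target

**Step count and risks**

Total step count: 15. Longest linear sequence: 11 steps (1, 2, 3, 5, 6, 9, 10, 11, 13, 14, 15).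

Steps most likely to fail:

Step 6. The cycloaddition must form two quaternary carbons from a diene with an inside methyl, the Lewis-basic pyranone competes for the catalyst, and the sense and level of induction are untested on this substrate. Fallback (auxiliary-controlled cationic cycloaddition instead of catalyst control): starting from 13, the enal is acetalised with anti-pentane-2,4-diol of the enantiomeric series that leads to 14 (PPTS, benzene, reflux) to give the chiral dioxane acetal of 13 F1. Ionisation with TMSOTf (cat.) and 2,6-di-tert-butylpyridine in CH2Cl2 at −78 °C triggers a Gassman-type ionic intramolecular Diels–Alder reaction through the more reactive alkoxyallyl cation, giving the dioxane acetal of the cycloadduct F2. Mild hydrolysis (PPTS, acetone–water) returns to the route at 14.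

Step 11. Hydrogenation may not stop at the enol lactone, or ketonisation may give a C1 epimer mixture (the two C1 epimers are estimated to be close in energy, so equilibration would not correct it). Fallback (C1 set by hydrogen delivery instead of protonation): starting from 20, all three C=C bonds are hydrogenated (H2, Pd/C, then Crabtree's catalyst [Ir(cod)(PCy3)(py)]PF6, H2, CH2Cl2). Hydrogen adds to the tetrasubstituted enol-lactone bond from the α face, anti to the angular methyl, giving the cis-fused saturated δ-lactone F3. K2CO3 in MeOH opens it to the hydroxy ester F4, and Dess–Martin oxidation of the secondary alcohol returns to the route at 22.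

Step 13. The ketone is hindered, so enolisation can outrun addition, and the intermediate alkoxide can attack the side-chain ester instead of the thioester. Fallback (reductive carbonyl coupling instead of enolate addition): starting from 22, a mixed McMurry coupling with acetone (5 equiv; TiCl3(DME)1.5, Zn–Cu, DME, reflux) gives the isopropylidene compound directly and returns to the route at 28, skipping 27; no new compound is made.

Further compounds
F1 | step 6 | 5-[(2E,4E)-hexa-2,4-dien-2-yl]-6-[(3E)-4-(trans-4,6-dimethyl-1,3-dioxan-2-yl)pent-3-en-1-yl]-2H-pyran-2-one (one enantiomer; diol-derived stereocentres left unspecified in the SMILES of F1 and F2) | CC1CC(C)OC(O1)/C(C)=C/CCC1=C(/C(C)=C/C=C/C)C=CC(=O)O1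
F2 | step 6 | (6aS,7S,8S,10aR)-7-(trans-4,6-dimethyl-1,3-dioxan-2-yl)-7,8,10a-trimethyl-5,6,6a,7,8,10a-hexahydro-3H-benzo[f]chromen-3-one | O=C1C=CC2=C(O1)CC[C@H]3[C@@]2(C)C=C[C@H](C)[C@]3(C)C1OC(C)CC(C)O1
F3 | step 11 | cis-fused saturated δ-lactone: 7-[(2,5-dimethoxy-3-methylphenyl)methyl]-7,8,10a-trimethyldodecahydro-3H-benzo[f]chromen-3-one (4a-H and 10b-H α) | O=C1CC[C@@H]2[C@H](O1)CC[C@H]1[C@@]2(C)CC[C@H](C)[C@]1(C)Cc1cc(OC)cc(C)c1OC
F4 | step 11 | methyl 3-[5-[(2,5-dimethoxy-3-methylphenyl)methyl]-2-hydroxy-5,6,8a-trimethyldecahydronaphthalen-1-yl]propanoate (2-OH β, 1-H α) | COC(=O)CC[C@@H]1[C@H](O)CC[C@H]2[C@@]1(C)CC[C@H](C)[C@]2(C)Cc1cc(OC)cc(C)c1OC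
F0 | step 13 | none | none
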